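The constants are made up; the flask was simulated.

In a one-step world an impurity would cost you in proportion to its share of the substrate, and 0.31 mM beside 12 mM of substrate is hardly any.

    reagent + free catalyst → catalyst intermediate A (k1 = 2.5 M⁻¹ s⁻¹, Ea1 = 38.0 kJ mol⁻¹)
    catalyst intermediate A ⇌ released group + catalyst intermediate B (K2 = 0.0073 M, k2 = 0.024 s⁻¹, Ea2 = 71.0 kJ mol⁻¹, ΔH2 = −1.00 kJ mol⁻¹)
    substrate + catalyst intermediate B → catalyst intermediate C (k3 = 2.5 M⁻¹ s⁻¹, Ea3 = 46.0 kJ mol⁻¹)
    catalyst intermediate C → free catalyst + target (k4 = 0.017 s⁻¹, Ea4 = 71.0 kJ mol⁻¹)
    free catalyst + impurity → spent catalyst (k5 = 46 M⁻¹ s⁻¹, Ea5 = 46.0 kJ mol⁻¹)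
    (constants at 5 °C)

the same everywhere: free catalyst 0.60 mM; impurity 0.31 mM; time 3.0 h
- beta: substrate 12 mM; reagent 12.0 mM (fed, over 40 min); temperature 5 °C; all else is in the flask from the start; the feed brings no volume worth counting
- gamma: substrate 12 mM (fed, over 40 min); reagent 12.0 mM; temperature 5 °C; all else is in the flask from the start; the feed brings no volume worth counting
- theta: substrate 12 mM; reagent 12.0 mM; temperature 5 °C; everything together at the start
- eta: substrate 12 mM (fed, over 40 min); reagent 12.0 mM; the addition at −15 °C, then warmed to 5 °C; the feed brings no volume worth counting

- constants are those at 5 °C; use the activation energies and enthalpies for any other temperature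

- the flask with the highest amount of target, in percent of the substrate charged ("all alike" if they lie within 1.5 percentage points) (beta / gamma / theta / eta / all alike)
- final target, as a percentage of the substrate charged, in beta
- final target, as a percentage of the substrate charged, in gamma
- final target, as a percentage of the substrate charged, in theta
- final target, as a percentage of the substrate charged, in eta

Yet the same impurity stands at half the 0.60 mM of free catalyst, so the two fractions point to very different costs. Write the balance of the impurity, which in these flasks is charged in the smaller amount and is the limiting reagent of its step. Each impurity lost is one spent catalyst, that step has no way back, and the catalyst comes free again each round. At the start of theta, the impurity takes a share of 32.2 % of the free catalyst's exits, so you expect the impurity to be used up. Charged catalyst minus charged impurity is 0.290 mM; call this the working catalyst. It must make 41.4 rounds per catalyst to finish the substrate.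

Now the clock of theta. Substrate and reagent are charged equally and leave one for one, so let c stand for both, neglecting what the catalyst holds between them, and c(released group) is the charge minus c. A round lasts two first-order times, 41.7 s and 58.8 s, plus two entry times and the falling back of catalyst intermediate B with released group, and those last three grow as c falls. The rate is the working catalyst divided by the round time. Integrated, the time to bring c to a fraction y of its charge is 1.40 h times minus ln y, plus 0.525 h times the fraction consumed. For y = 0.167 this gives 2.94 h, less than the 3.0 h allowed, so you commit to a little over 83.3 % for theta. Rounds then last 774 s. Counting the cold feed of eta as 40 min of lost time at that pace puts eta lower than theta by 7.49 % of the substrate charged.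

The forecast gives 81 % for beta, 82 % for gamma, 84 % for theta and 77 % for eta, and names theta, on the grounds that “Slow feeding only starves the cycle early”.

The flasks end at 81.1 % in beta, 81.8 % in gamma, 84.0 % in theta and 76.6 % in eta, so theta leads. In theta at 3.00 h, the impurity stands at 0 % of its charge and spent catalyst at 51.7 % of the catalyst charged, and the working catalyst was reckoned at 48.3 % of that charge. Now take eta's neighbour with 0.15 mM of free catalyst, less than the impurity. Its working catalyst comes to −0.160 mM, so the balance leaves 51.6 % of the impurity over. That flask holds 51.6 % of its impurity, 0 % free catalyst and 3.91 % target at 3.00 h.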